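## Structural features

The target is a cembrane-type 14-membered carbocycle with no heteroatom in the ring. Numbered from the isopropenyl-bearing carbon as C1, it has three trisubstituted ring alkenes: C4=C5 (E) and C7=C8 (Z), which share the doubly allylic C6 methylene as a skipped diene, and C12=C13, across which ring carbons C11 and C14 are cis and the exocyclic acetoxymethyl carbon on C12 is trans to C14. C1 (R) and C14 (S) are contiguous stereocentres, C14 carrying a secondary allylic acetate. The third stereocentre, C9 (S), is a free secondary allylic alcohol on the far side of the Z alkene, too remote to be relayed from the C1/C14 pair. The fragile elements are the two allylic acetates flanking C12=C13 (ionisation, allylic transposition, acyl migration), the free C9 carbinol that must be told apart from two acylated oxygens, the Z alkene, which isomerises easily once conjugated to a carbonyl group, and the C6 methylene, which becomes acidic when C9 is a ketone. The real difficulty is closing a flexible all-carbon 14-membered ring with three alkene geometries intact and three oxygens differentiated. The unit C12(CH2OAc)=C13–C14(OAc) is the reduced form of a γ-oxygenated, α-substituted E-enoate, so C12=C13 can be made by olefination of a C13 aldehyde with a C12 phosphonoacetate; this is the feature the key step uses to close the ring. The aldehyde partner (C13, C14, C1 to C5 and the isopropenyl group) maps atom for atom onto ring-opened (S)-limonene, whose stereocentre becomes C1 with the required (R) configuration.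

## Logic of the disconnections

From 29 back to 25 only C–O and C–H bonds change. The two acetyl C–O bonds are cut (28 to 27), O9 and O14 are returned to a tert-butyldimethylsilyl and a triethylsilyl ether (29 to 28, 27 to 26), and the exocyclic carbon on C12 is raised to a methyl ester (26 to 25). The allylic acetates are the most labile groups and belong at the end, and O9 must stay distinguishable from the other two oxygens. The gain is a ring, 25, with one ester and two silyl ethers of graded lability. The forward demand is that the triethylsilyl ether falls before the tert-butyldimethylsilyl ether and that the last desilylation is neither basic nor strongly acidic.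

25 is cut at C12=C13, the one ring bond that can be formed as a C=C bond with the ester as activating group. This opens the ring to 24, with a phosphonoacetate at C12 and an aldehyde at C13. The gain is the largest of the plan: the macrocycle disappears and both chain ends become ordinary carbonyl chemistry. The demands are E geometry (ester trans to C14), high dilution, and a base too weak to enolise the α-silyloxy aldehyde.

24 is traced to 23 by returning C13 to a primary triethylsilyl ether, to 22 by cutting the O9–Si bond, and to 21 by cutting the C9–H bond. A 1,2-bis(triethylsilyl) ether releases the α-silyloxy aldehyde in one oxidative step, and a C9 ketone is what the next cut needs. The demands are an oxidation that distinguishes primary from secondary triethylsilyl ether, and reagent-controlled hydride delivery to a Z-alkenyl ketone, since no nearby stereocentre can direct it.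

21 is cut at C11–C12 into 19 and 20. The C9 ketone makes C11 an acceptor for the soft phosphonoacetate carbanion, so the bond forms without an activation step and brings in C12 with both substituents. The gain is a commercial reagent and a shorter chain. The demand is selectivity for the vinyl terminus over the trisubstituted enone under catalysis mild enough for the acidified C6 methylene of 19.

19 is cut at C9–C10 into 17 and 18. The N-methoxy-N-methyl amide is chosen because addition stops at the ketone, so the sensitive dienone exists for one step only. The demand is that the amine released on work-up does not add to the vinyl ketone.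

17 is cut at C5–C6 and at C4–CH3, giving 11, 15 and AlMe3. One operation (carbometalation, then allylation) forms both bonds and fixes the E geometry of C4=C5 by syn addition, while the Z geometry of C7=C8 is imported ready-made. The gain is convergence on two fragments of similar size. The demand is allylation at C6 with retention of both geometries, and tolerance of silyl ethers and amide toward the alane.

15 goes back through 13 to 12 by exchanging chloride for hydroxyl and closing the lactone. The five-membered ring of 12 holds C6 and C9 cis, so the Z alkene needs no stereoselective step. The demand is ring opening at the acyl carbon without isomerisation and no re-lactonisation before the hydroxyl is converted.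

11 is traced to 10 (two O–Si bonds), to 9 (N–O in place of O–H) and to 7 by cutting the C14–O bond. Oxygenation α to an aldehyde by enamine catalysis creates C14 under catalyst control beside the existing C1 centre, so the second centre of the contiguous pair costs one step. The demand is catalyst control over a β-branched aldehyde and immediate reduction of the labile product.

7 is traced to 6 and 4 (aldehyde masked as acetal, alkyne returned to the methyl ketone), and 4 to 1 by re-joining the two carbonyl carbons into the ring alkene. 1 supplies C1 in the correct configuration together with nine further carbons. The demands are selective cleavage of the ring alkene beside the isopropenyl group, differentiation of the two new termini, and enolisation of the methyl ketone toward the methyl group.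

## Other disconnections considered

Alternative 1: The ring is cut at C1–C14 and the isopropenyl group is read as the remains of a 2-methylallyl ether, which leads back to the 17-membered propargyl allyl ether A1. In the forward direction a chiral lithium amide removes a proton from the propargylic O–CH2 group (the future C14). The carbanion undergoes a [2,3]-Wittig shift onto the allyl terminus, forming C1–C14, freeing the isopropenyl group and contracting the ring to the propargylic alcohol A2.
- In its favour: the ring C–C bond is made by contraction of an existing ring, the large ring itself is closed by O-alkylation, C1 and C14 are created together with their relative configuration set by the envelope transition state, and no epimerisable aldehyde is involved. On these points it is the equal of, or better than, the chosen plan.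
- Against it here: the absolute configuration depends on how well the chiral base distinguishes two diastereotopic protons in a substrate that already carries C9, whereas the chosen plan takes C1 from the chiral pool and C14 from a catalyst with a well-understood facial bias. A [1,2]-shift and deprotonation on the allylic side compete.
- Against it here: A2 has an alkyne where the target has C12(CH2OAc)=C13. Converting it needs syn addition of hydrogen at C13 and a one-carbon unit at C12; the hydroxyl-directed hydroalumination that gives this regiochemistry is an anti addition and would place C11 and C14 trans.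
- Step economy: the two plans are probably close up to the ring, but A2 then needs three or four further operations of uncertain regiocontrol, while the chosen olefination delivers ring, alkene geometry and the C12 carbon substituent together.

Alternative 2: The cut is C1–C2 with an extra carboxyl group on C2, leading back to the 18-membered lactone A3, whose acyl part ends at C2 and whose alcohol part is the 2-methylallyl unit ending at C1. Forward, enolisation and O-silylation give the silyl ketene acetal, whose [3,3] shift (Ireland–Claisen) forms C1–C2, releases the isopropenyl group and contracts the ring to the acid A4.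
- In its favour: the large ring is closed by lactonisation, one of the most dependable macrocyclisations and in this respect better than a macrocyclic olefination. The C–C bond then forms in a concerted intramolecular step, and the configuration at C2 does not matter.
- Against it here: C1 is created in the rearrangement. Its configuration depends on ketene acetal geometry, on chair versus boat in a ring-embedded transition state, and on the facial bias of the adjacent C14 silyloxy centre; none is as secure as taking C1 from limonene.
- Against it here: the carboxyl group must be removed afterwards by radical decarboxylation (two more steps) in a molecule with four alkenes.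
- Equal point: the E-configured C12=C13 unit must be built separately in the open chain, where olefination is at least as selective as in a macrocycle.
- Step economy: longer by the lactone formation, the decarboxylation and the separate construction of C12=C13.

Alternative 3: The cut is C2–C3, leading back to the open-chain sulfone A5 with a phenylsulfonyl group on C2 and a primary allylic chloride at C3. Forward, LiN(iPr)2 deprotonates C2 and the carbanion displaces chloride in an intramolecular SN2 reaction, closing the ring to A6; the sulfone is removed reductively afterwards.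
- In its favour: alkylation of sulfone-stabilised carbanions with allylic halides is a classical route to 14-membered isoprenoid rings and, as a ring closure, at least the equal of the chosen olefination. The C2 configuration is irrelevant. The reacting carbons are remote from C14, so no stereocentre is at risk during cyclisation, a real advantage over an α-silyloxy aldehyde. C12=C13 would be set beforehand in the open chain.
- Against it here: A5 must already contain all three stereocentres and all three alkenes, so nothing of the chosen route is saved. C2 of the limonene-derived unit is an unfunctionalised methylene, so the sulfone cannot be introduced without giving up the direct mapping onto limonene or adding steps.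
- Against it here: the strong base meets several allylic and doubly allylic hydrogens and an allylic chloride that can also react in an SN2′ sense, and desulfonylation adds a step.
- Mechanism: the alkylation is irreversible and kinetically controlled; the olefination is reversible up to the elimination and so corrects itself toward the E-alkene.
- Step economy: the chosen plan is shorter by about three steps, because its ring-closing reaction also installs the C12 substituent and needs no auxiliary group.

Key step: step 15

Remarks on the chemistry:
- C12 of the open-chain phosphonates 21 to 24 is not controlled; both epimers converge in step 15, so their SMILES leave C12 undefined. The hydroperoxide carbon of 2 and 3 is likewise undefined and is lost within step 1.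
- Configuration check: ring-opened (S)-limonene supplies C1 as (R) in the ring; L-proline is the enantiomer that gives the (14S) centre; the (R)-oxazaborolidine is the enantiomer expected to give (9S).
- 24 is generated from 23 in one oxidative step and cyclised without purification, so the epimerisable α-silyloxy aldehyde is kept for hours only.
- The allylic chloride 15 is assumed stable enough for immediate use; it is not stored.

## Route

Step 1
Reactants: 1 (S)-limonene
Product: 4 (5S)-7,7-dimethoxy-5-(prop-1-en-2-yl)heptan-2-one, via hydroperoxy aldehyde 2 (not isolated), via hydroperoxy acetal 3 (not isolated)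
Conditions: O3, CH2Cl2/MeOH 5:1, Sudan Red 7B end-point, −78 °C; TsOH·H2O (cat.), 23 °C; NaHCO3, then Me2S, 23 °C
Reagents that add atoms: ozone ([O-][O+]=O); methanol (CO)
Why: Ozone attacks the electron-rich trisubstituted ring alkene much faster than the isopropenyl group, and the dye end-point stops the addition there. In methanol the carbonyl oxide is trapped as a methoxy hydroperoxide at the former C–CH3 carbon, the free aldehyde is acetalised while that carbon is still masked, and Me2S then releases the methyl ketone (ozonolytic cleavage of a cycloalkene to terminally differentiated products); the stereocentre is untouched and becomes C1.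

Step 2
Reactants: 4 (5S)-7,7-dimethoxy-5-(prop-1-en-2-yl)heptan-2-one
Product: 6 (5S)-7,7-dimethoxy-5-(prop-1-en-2-yl)hept-1-yne, via enol phosphate 5 (not isolated)
Conditions: LiN(iPr)2 (1.1 equiv), THF, −78 °C; ClP(O)(OEt)2, −78 → 23 °C; LiN(iPr)2 (2.3 equiv), −78 → 23 °C; aq. NH4Cl
Reagents that add atoms: none
Why: Kinetic deprotonation occurs at the methyl group of the methyl ketone, O-phosphorylation gives the terminal enol phosphate, and base-induced elimination of diethyl phosphate gives the 1-alkyne (Negishi conversion of methyl ketones into terminal alkynes); the acetal is inert to base.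

Step 3
Reactants: 6 (5S)-7,7-dimethoxy-5-(prop-1-en-2-yl)hept-1-yne
Product: 7 (3S)-3-(prop-1-en-2-yl)hept-6-ynal
Conditions: 5% aq. oxalic acid, THF, 23 °C
Reagents that add atoms: water (O)
Why: Mild aqueous acid hydrolyses the dimethyl acetal without hydrating the isopropenyl group or the alkyne; the stereocentre is β to the carbonyl and cannot epimerise. The volatile aldehyde is used directly.

Step 4
Reactants: 7 (3S)-3-(prop-1-en-2-yl)hept-6-ynal
Product: 9 (2R,3R)-2-(phenylaminooxy)-3-(prop-1-en-2-yl)hept-6-yn-1-ol, via anilinooxy aldehyde 8 (not isolated)
Conditions: PhNO (1.1 equiv), L-proline (0.3 equiv), DMSO, 23 °C; then NaBH4, MeOH, 0 °C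
Reagents that add atoms: nitrosobenzene (O=Nc1ccccc1)
Why: In this proline-catalysed α-aminoxylation the enamine of 7 attacks the oxygen of nitrosobenzene, which is hydrogen-bonded to the carboxylic acid of L-proline, so the catalyst sets the new C–O centre (the future C14) largely independently of the β-stereocentre. NaBH4 reduces the labile α-aminoxy aldehyde in the same flask before it can epimerise or oligomerise.

Step 5
Reactants: 9 (2R,3R)-2-(phenylaminooxy)-3-(prop-1-en-2-yl)hept-6-yn-1-ol
Product: 10 (2R,3R)-3-(prop-1-en-2-yl)hept-6-yne-1,2-diol
Conditions: Zn dust, AcOH, THF, 23 °C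
Reagents that add atoms: none
Why: Zinc in acetic acid cleaves the weak N–O bond reductively and leaves the terminal alkyne and the isopropenyl group untouched.

Step 6
Reactants: 10 (2R,3R)-3-(prop-1-en-2-yl)hept-6-yne-1,2-diol
Product: 11 (2R,3R)-3-(prop-1-en-2-yl)-1,2-bis(triethylsilyloxy)hept-6-yne
Conditions: Et3SiCl (2.5 equiv), imidazole, DMAP (cat.), CH2Cl2, 0 → 23 °C
Reagents that add atoms: chlorotriethylsilane (CC[Si](Cl)(CC)CC)
Why: This is a standard bis-silylation; both ethers survive base, organometallics and the alane, and they are told apart later because only the primary one is oxidised under Swern conditions.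

Step 7
Reactants: 12 3-methyl-2(5H)-furanone
Product: 13 (Z)-4-hydroxy-N-methoxy-N,2-dimethylbut-2-enamide
Conditions: MeNH(OMe)·HCl (2 equiv), AlMe3 (2 equiv), CH2Cl2, 0 → 23 °C; aq. KNaC4H4O6
Reagents that add atoms: N,O-dimethylhydroxylamine hydrochloride (CNOC.Cl)
Why: The aluminium amide opens the lactone at the acyl C–O bond only (Weinreb amidation), so the Z geometry enforced by the five-membered ring is carried into the open chain. The product is used at once because acid would close it back to the lactone.

Step 8
Reactants: 13 (Z)-4-hydroxy-N-methoxy-N,2-dimethylbut-2-enamide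
Product: 15 (Z)-4-chloro-N-methoxy-N,2-dimethylbut-2-enamide, via mesylate 14 (not isolated)
Conditions: MsCl, 2,4,6-collidine, LiCl, DMF, 0 °C
Reagents that add atoms: lithium chloride ([Li+].[Cl-])
Why: The allylic mesylate is displaced in situ by chloride in an SN2 reaction without allylic transposition or Z/E change (Collington–Meyers chlorination). The chloride is used promptly to forestall O-alkylation by its own amide carbonyl.

Step 9
Reactants: 11 (2R,3R)-3-(prop-1-en-2-yl)-1,2-bis(triethylsilyloxy)hept-6-yne; 15 (Z)-4-chloro-N-methoxy-N,2-dimethylbut-2-enamide
Product: 17 (2Z,5E)-dienyl N-methoxy-N-methyl amide carrying the C13/C14 bis(triethylsilyl) ether, via alkenylalane 16 (not isolated)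
Conditions: AlMe3 (2.0 equiv), Cp2ZrCl2 (0.25 equiv), CH2Cl2, 23 °C; volatiles removed; then 15 (1.1 equiv), Pd(PPh3)4 (5 mol%), THF, 0 → 23 °C
Reagents that add atoms: trimethylaluminium (C[Al](C)C)
Why: Zirconium-catalysed syn-carboalumination of the terminal alkyne (Negishi) puts methyl on C4 and aluminium on C5 on the same side, which fixes C4=C5 as E. Allylation of the alkenylalane under zerovalent palladium catalysis then forms C5–C6 at the primary terminus of the π-allyl unit with retention of both geometries; the Z geometry of C7=C8 should hold because syn/anti exchange would need palladium σ-bonded to the fully substituted C8. Silyl ethers, isopropenyl group and amide do not react with the alane once excess AlMe3 is removed.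

Step 10
Reactants: 17 (2Z,5E)-dienyl N-methoxy-N-methyl amide; 18 vinylmagnesium bromide
Product: 19 (4Z,7E)-cross-conjugated trienone with C9 ketone and C10=C11 vinyl group
Conditions: CH2=CHMgBr (3 equiv), THF, −78 → 0 °C; poured into cold aq. NH4Cl
Reagents that add atoms: none
Why: The Grignard reagent adds once to the N-methoxy-N-methyl amide, whose chelated tetrahedral intermediate collapses to the ketone only on work-up; the inverse quench protonates the released amine before it can add to the vinyl ketone. 19 is sensitive to base and acid and is taken on crude.

Step 11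
Reactants: 19 (4Z,7E)-cross-conjugated trienone; 20 methyl diethylphosphonoacetate
Product: 21 C9 keto C12 phosphonoacetate (C12 epimers)
Conditions: 20 (2 equiv), NaH (0.1 equiv), THF, −40 → −20 °C; AcOH quench
Reagents that add atoms: none
Why: Base-catalysed Michael addition of the phosphonoacetate carbanion occurs at the unsubstituted vinyl terminus C11, which is far more electrophilic than the α-methyl-β-alkyl Z-enone. The only base present is the phosphonate anion, which limits deprotonation at C6, Z-to-E isomerisation and a second, ring-forming Michael addition; excess 20 suppresses double addition.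

Step 12
Reactants: 21 C9 keto C12 phosphonoacetate
Product: 22 (9S)-hydroxy C12 phosphonoacetate
Conditions: (R)-2-methyl-CBS-oxazaborolidine (1.0 equiv), catecholborane (2 equiv), toluene, −78 °C; MeOH; pH 7 buffer
Reagents that add atoms: none
Why: In this Corey–Bakshi–Shibata reduction the oxazaborolidine boron binds the ketone oxygen anti to the larger, α-branched alkenyl group and hydride is delivered to the face that should give the (9S) carbinol, the alkenyl group playing the role of the aryl group in the (R)-catalyst/(S)-1-arylalkanol correlation. Catecholborane at −78 °C reduces neither ester nor alkenes, and any 9-epimer becomes separable after step 15, when C12 is no longer stereogenic.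

Step 13
Reactants: 22 (9S)-hydroxy C12 phosphonoacetate
Product: 23 (9S)-tert-butyldimethylsilyl ether with C13/C14 bis(triethylsilyl) ether and C12 phosphonoacetate
Conditions: t-BuMe2SiOTf (1.3 equiv), 2,6-lutidine, CH2Cl2, −78 °C
Reagents that add atoms: tert-butyldimethylsilyl trifluoromethanesulfonate (CC(C)(C)[Si](C)(C)OS(=O)(=O)C(F)(F)F)
Why: The silyl triflate with a hindered pyridine base silylates the hindered allylic carbinol within minutes at low temperature, which also removes the hydroxyl before it can lactonise onto the δ-ester; triethylsilyl ethers, ester and phosphonate are unaffected.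

Step 14
Reactants: 23 (9S)-tert-butyldimethylsilyl ether with C13/C14 bis(triethylsilyl) ether
Product: 24 seco C13 aldehyde with C14 triethylsilyl ether and C12 phosphonoacetate
Conditions: (COCl)2 (4 equiv), DMSO (8 equiv), CH2Cl2, −78 → −40 °C; Et3N, −78 → 0 °C
Reagents that add atoms: none
Why: Under Swern conditions the chlorosulfonium reagent attacks the unhindered primary triethylsilyl ether, Et3SiCl is lost and the alkoxysulfonium ion collapses to the aldehyde with Et3N, while secondary triethylsilyl and tert-butyldimethylsilyl ethers stay (known selective oxidative deprotection of primary triethylsilyl ethers). Et3N is too weak to deprotonate the phosphonoacetate, so no olefination occurs here.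

Step 15
Reactants: 24 seco C13 aldehyde with C14 triethylsilyl ether and C12 phosphonoacetate
Product: 25 macrocyclic E-enoate with methyl ester on C12
Conditions: LiCl (20 equiv), i-Pr2NEt (10 equiv), MeCN, 23 °C; 24 added by syringe pump over 10 h, final 1 mM
Reagents that add atoms: none
Why: Li+ chelates the phosphoryl and ester oxygens of the C12 phosphonoacetate, which lets the amine deprotonate C12; the lithium enolate adds reversibly to the C13 aldehyde, and the adduct closes to an oxaphosphetane whose syn-elimination of lithium diethyl phosphate forms C12=C13. This is a Horner–Wadsworth–Emmons olefination under Masamune–Roush conditions run intramolecularly, the closest known type being phosphonoacetate–aldehyde macrocyclisations to macrocyclic enoates. The one ring formed is the 14-membered carbocycle, closed end to end by 14-exo-trig addition of the C12 carbanion to the C13 carbonyl, with slow addition keeping the concentration of open-chain material low. No stereocentre is created, and the two C12 epimers of 24 converge because C12 becomes sp2. The first selectivity needed is E geometry (ester trans to C14, hence C11 and C14 cis in the ring): reversible addition lets the α-alkyl phosphonoacetate funnel through the less crowded oxaphosphetane with C14 anti to the ester, and a cis ring junction for a trisubstituted alkene is also the unstrained one in a 14-membered ring. The second is retention at C14, α to the aldehyde, which is served by the weak amine base, by the bulky triethylsilyloxy group beside the α-hydrogen, and by the absence of alkoxide or amide bases. The C6 methylene and the silyl ethers are inert here because C9 is no longer a ketone.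

Step 16
Reactants: 25 macrocyclic E-enoate with methyl ester on C12
Product: 26 macrocyclic C12 hydroxymethyl compound with C14 triethylsilyl and C9 tert-butyldimethylsilyl ethers
Conditions: i-Bu2AlH (3 equiv), CH2Cl2, −78 °C; aq. KNaC4H4O6
Reagents that add atoms: none
Why: i-Bu2AlH reduces the conjugated methyl ester in a 1,2 sense to the primary allylic alcohol at −78 °C; silyl ethers and isolated alkenes are inert.

Step 17
Reactants: 26 macrocyclic C12 hydroxymethyl compound
Product: 27 macrocyclic C14 hydroxy C12 hydroxymethyl diol with C9 tert-butyldimethylsilyl ether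
Conditions: PPTS (0.2 equiv), MeOH/CH2Cl2 1:1, 0 °C
Reagents that add atoms: none
Why: Mild acid-catalysed methanolysis removes the triethylsilyl ether, which is cleaved much faster than the tert-butyldimethylsilyl ether, so O14 is freed while O9 stays masked.

Step 18
Reactants: 27 macrocyclic diol with C9 tert-butyldimethylsilyl ether
Product: 28 macrocyclic diacetate with C9 tert-butyldimethylsilyl ether
Conditions: Ac2O, pyridine, DMAP (cat.), CH2Cl2, 0 → 23 °C
Reagents that add atoms: acetic anhydride (CC(=O)OC(C)=O)
Why: Both the primary and the secondary allylic hydroxyl are acylated under nucleophilic catalysis; no base strong enough for acyl migration or elimination is present.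

Step 19
Reactants: 28 macrocyclic diacetate with C9 tert-butyldimethylsilyl ether
Product: 29 target CNP0097266.2
Conditions: HF·pyridine, pyridine, THF, 0 → 23 °C
Reagents that add atoms: none
Why: Buffered HF·pyridine cleaves the remaining silyl ether; it is neither basic enough to move or remove the allylic acetates nor acidic enough to ionise them.

## Compound list

1 | (S)-limonene, (4S)-1-methyl-4-(prop-1-en-2-yl)cyclohex-1-ene | CC1=CC[C@H](CC1)C(C)=C | starting material
2 | (3S)-6-hydroperoxy-6-methoxy-3-(prop-1-en-2-yl)heptanal, formed in the flask | O=CC[C@H](CCC(C)(OC)OO)C(C)=C | intermediate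
3 | (5S)-2-hydroperoxy-2,7,7-trimethoxy-5-(prop-1-en-2-yl)heptane, formed in the flask | COC(OC)C[C@H](CCC(C)(OC)OO)C(C)=C | intermediate
4 | (5S)-7,7-dimethoxy-5-(prop-1-en-2-yl)heptan-2-one | COC(OC)C[C@H](CCC(C)=O)C(C)=C | intermediate
5 | diethyl (5S)-7,7-dimethoxy-5-(prop-1-en-2-yl)hept-1-en-2-yl phosphate, formed in the flask | COC(OC)C[C@H](CCC(=C)OP(=O)(OCC)OCC)C(C)=C | intermediate
6 | (5S)-7,7-dimethoxy-5-(prop-1-en-2-yl)hept-1-yne | COC(OC)C[C@H](CCC#C)C(C)=C | intermediate
7 | (3S)-3-(prop-1-en-2-yl)hept-6-ynal | O=CC[C@H](CCC#C)C(C)=C | intermediate
8 | (2R,3R)-2-(phenylaminooxy)-3-(prop-1-en-2-yl)hept-6-ynal, formed in the flask | O=C[C@H](ONc1ccccc1)[C@H](CCC#C)C(C)=C | intermediate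
9 | (2R,3R)-2-(phenylaminooxy)-3-(prop-1-en-2-yl)hept-6-yn-1-ol | OC[C@H](ONc1ccccc1)[C@H](CCC#C)C(C)=C | intermediate
10 | (2R,3R)-3-(prop-1-en-2-yl)hept-6-yne-1,2-diol | OC[C@H](O)[C@H](CCC#C)C(C)=C | intermediate
11 | (2R,3R)-3-(prop-1-en-2-yl)-1,2-bis(triethylsilyloxy)hept-6-yne | CC[Si](CC)(CC)OC[C@H](O[Si](CC)(CC)CC)[C@H](CCC#C)C(C)=C | intermediate
12 | 3-methyl-2(5H)-furanone | CC1=CCOC1=O | starting material
13 | (Z)-4-hydroxy-N-methoxy-N,2-dimethylbut-2-enamide | OC/C=C(/C)C(=O)N(C)OC | intermediate
14 | (Z)-4-[methoxy(methyl)amino]-3-methyl-4-oxobut-2-enyl methanesulfonate, formed in the flask | CS(=O)(=O)OC/C=C(/C)C(=O)N(C)OC | intermediate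
15 | (Z)-4-chloro-N-methoxy-N,2-dimethylbut-2-enamide | ClC/C=C(/C)C(=O)N(C)OC | intermediate
16 | dimethyl[(1E,5R,6R)-2-methyl-5-(prop-1-en-2-yl)-6,7-bis(triethylsilyloxy)hept-1-enyl]alane, formed in the flask | CC[Si](CC)(CC)OC[C@H](O[Si](CC)(CC)CC)[C@H](CC/C(C)=C/[Al](C)C)C(C)=C | intermediate
17 | (2Z,5E,9R,10R)-N-methoxy-N,2,6-trimethyl-9-(prop-1-en-2-yl)-10,11-bis(triethylsilyloxy)undeca-2,5-dienamide | CC[Si](CC)(CC)OC[C@H](O[Si](CC)(CC)CC)[C@H](CC/C(C)=C/C/C=C(/C)C(=O)N(C)OC)C(C)=C | intermediate
18 | vinylmagnesium bromide, CH2=CHMgBr | C=C[Mg]Br | starting material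
19 | (4Z,7E,11R,12R)-4,8-dimethyl-11-(prop-1-en-2-yl)-12,13-bis(triethylsilyloxy)trideca-1,4,7-trien-3-one | CC[Si](CC)(CC)OC[C@H](O[Si](CC)(CC)CC)[C@H](CC/C(C)=C/C/C=C(/C)C(=O)C=C)C(C)=C | intermediate
20 | methyl diethylphosphonoacetate, methyl 2-(diethoxyphosphoryl)acetate | COC(=O)CP(=O)(OCC)OCC | starting material
21 | methyl (6Z,9E,13R,14R)-2-(diethoxyphosphoryl)-6,10-dimethyl-5-oxo-13-(prop-1-en-2-yl)-14,15-bis(triethylsilyloxy)pentadeca-6,9-dienoate, C2 epimers | CC[Si](CC)(CC)OC[C@H](O[Si](CC)(CC)CC)[C@H](CC/C(C)=C/C/C=C(/C)C(=O)CCC(C(=O)OC)P(=O)(OCC)OCC)C(C)=C | intermediate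
22 | methyl (5S,6Z,9E,13R,14R)-2-(diethoxyphosphoryl)-5-hydroxy-6,10-dimethyl-13-(prop-1-en-2-yl)-14,15-bis(triethylsilyloxy)pentadeca-6,9-dienoate, C2 epimers | CC[Si](CC)(CC)OC[C@H](O[Si](CC)(CC)CC)[C@H](CC/C(C)=C/C/C=C(/C)[C@@H](O)CCC(C(=O)OC)P(=O)(OCC)OCC)C(C)=C | intermediate
23 | methyl (5S,6Z,9E,13R,14R)-5-(tert-butyldimethylsilyloxy)-2-(diethoxyphosphoryl)-6,10-dimethyl-13-(prop-1-en-2-yl)-14,15-bis(triethylsilyloxy)pentadeca-6,9-dienoate, C2 epimers | CC[Si](CC)(CC)OC[C@H](O[Si](CC)(CC)CC)[C@H](CC/C(C)=C/C/C=C(/C)[C@@H](O[Si](C)(C)C(C)(C)C)CCC(C(=O)OC)P(=O)(OCC)OCC)C(C)=C | intermediate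
24 | methyl (5S,6Z,9E,13R,14R)-5-(tert-butyldimethylsilyloxy)-2-(diethoxyphosphoryl)-6,10-dimethyl-15-oxo-13-(prop-1-en-2-yl)-14-(triethylsilyloxy)pentadeca-6,9-dienoate, C2 epimers | O=C[C@H](O[Si](CC)(CC)CC)[C@@H](C(C)=C)CC/C(C)=C/C/C=C(/C)[C@@H](O[Si](C)(C)C(C)(C)C)CCC(C(=O)OC)P(=O)(OCC)OCC | intermediate
25 | methyl (1E,3S,4R,7E,10Z,12S)-12-(tert-butyldimethylsilyloxy)-7,11-dimethyl-4-(prop-1-en-2-yl)-3-(triethylsilyloxy)cyclotetradeca-1,7,10-triene-1-carboxylate | C=C(C)[C@H]1CC/C(C)=C/C/C=C(/C)[C@@H](O[Si](C)(C)C(C)(C)C)CC/C(C(=O)OC)=C\[C@@H]1O[Si](CC)(CC)CC | intermediate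
26 | [(1E,3S,4R,7E,10Z,12S)-12-(tert-butyldimethylsilyloxy)-7,11-dimethyl-4-(prop-1-en-2-yl)-3-(triethylsilyloxy)cyclotetradeca-1,7,10-trien-1-yl]methanol | C=C(C)[C@H]1CC/C(C)=C/C/C=C(/C)[C@@H](O[Si](C)(C)C(C)(C)C)CC/C(CO)=C\[C@@H]1O[Si](CC)(CC)CC | intermediate
27 | [(1E,3S,4R,7E,10Z,12S)-12-(tert-butyldimethylsilyloxy)-3-hydroxy-7,11-dimethyl-4-(prop-1-en-2-yl)cyclotetradeca-1,7,10-trien-1-yl]methanol | C=C(C)[C@H]1CC/C(C)=C/C/C=C(/C)[C@@H](O[Si](C)(C)C(C)(C)C)CC/C(CO)=C\[C@@H]1O | intermediate
28 | [(1E,3S,4R,7E,10Z,12S)-3-acetoxy-12-(tert-butyldimethylsilyloxy)-7,11-dimethyl-4-(prop-1-en-2-yl)cyclotetradeca-1,7,10-trien-1-yl]methyl acetate | C=C(C)[C@H]1CC/C(C)=C/C/C=C(/C)[C@@H](O[Si](C)(C)C(C)(C)C)CC/C(COC(C)=O)=C\[C@@H]1OC(C)=O | intermediate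
29 | CNP0097266.2, [(1E,3S,4R,7E,10Z,12S)-3-acetoxy-12-hydroxy-7,11-dimethyl-4-(prop-1-en-2-yl)cyclotetradeca-1,7,10-trien-1-yl]methyl acetate | C=C(C)[C@H]1CC/C(C)=C/C/C=C(/C)[C@@H](O)CC/C(COC(C)=O)=C\[C@@H]1OC(C)=O | target

## Step count and least certain steps

Total: 19 steps. Longest linear sequence: 17 steps (steps 1 to 6 and 9 to 19); steps 7 and 8 form a two-step branch.

Step 15 (key step). The most likely failure is enolisation of the α-silyloxy aldehyde during a slow ring closure, which would erode the C14 configuration, together with intermolecular olefination if the effective concentration rises. The carbanion is present only in small equilibrium concentration and the 14-membered closure has no conformational bias, so the aldehyde waits in a basic medium. The fallback moves the control of C14 from protection during the cyclisation to correction after it. It sets out from 24: the cyclisation is run as before and 25 is separated from the 14-epimeric macrocyclic enoate F1. F1 is desilylated at O14 (PPTS, MeOH) to the 14-epimeric hydroxy enoate F2. Mitsunobu esterification (PhCO2H, PPh3, diisopropyl azodicarboxylate) inverts C14 and gives the (14S)-benzoate F3. i-Bu2AlH then cleaves the benzoate and reduces the methyl ester in one operation, and the route is rejoined at 27.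

Step 9. The most likely failure is partial Z-to-E isomerisation of C7=C8 in the electron-poor π-allyl palladium intermediate (the amide carbonyl on C8 makes a palladium enolate form conceivable), or loss of 15 by cyclisation onto its own carbonyl oxygen before coupling. The fallback builds the Z alkene by olefination. It sets out from 11, which is carboaluminated as in step 9; the alkenylalane is converted to its ate complex with n-BuLi and opened with ethylene oxide to the homoallylic alcohol F4. Buffered Dess–Martin oxidation (NaHCO3) gives the β,γ-unsaturated aldehyde F5, which is used at once. Still–Gennari olefination with methyl 2-[bis(2,2,2-trifluoroethoxy)phosphoryl]propanoate (KN(SiMe3)2, 18-crown-6, THF, −78 °C) gives the Z-enoate F6. Amidation with MeNH(OMe)·HCl and i-PrMgCl brings the route back at 17.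

Step 12. The most likely failure is poor facial discrimination, because the Z-alkenyl group cannot lie coplanar with the carbonyl and the two ketone substituents are then less clearly differentiated; the C12 epimer mixture also hides the outcome until after step 15. The fallback replaces the Michael addition and reduction by an auxiliary-controlled acetate aldol addition that forms C9–C10 and sets C9 together. It sets out from 17, which is reduced with i-Bu2AlH at −78 °C to the Z-enal F7. The doubly lithiated acetate of (S)-1,1,2-triphenylethane-1,2-diol (2 LiN(iPr)2, THF, −78 °C), the enantiomer expected to give the (9S) carbinol, adds to F7 to give the β-hydroxy ester F8, whose minor diastereomer can be removed. Silylation (t-BuMe2SiOTf, 2,6-lutidine) gives F9, and reduction with i-Bu2AlH releases the auxiliary diol and gives the primary alcohol F10. I2, PPh3 and imidazole give the iodide F11, and alkylation of the sodium salt of 20 (NaH, DMF) with F11 brings the route back at 23.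

Step 14. The most likely failure is incomplete discrimination between the primary and the secondary triethylsilyl ether, or attack of the activated sulfoxide on the phosphonoacetate methine. The fallback separates deprotection from oxidation. It sets out from 23: buffered HF·pyridine (pyridine, THF, 0 °C) removes only the primary triethylsilyl ether and gives the primary alcohol F12. Dess–Martin periodinane with NaHCO3 then oxidises F12 to 24.

## Further compounds

F1 | step 15 | 14-epimer of 25, methyl (1E,3R,4R,7E,10Z,12S)-12-(tert-butyldimethylsilyloxy)-7,11-dimethyl-4-(prop-1-en-2-yl)-3-(triethylsilyloxy)cyclotetradeca-1,7,10-triene-1-carboxylate | C=C(C)[C@H]1CC/C(C)=C/C/C=C(/C)[C@@H](O[Si](C)(C)C(C)(C)C)CC/C(C(=O)OC)=C\[C@H]1O[Si](CC)(CC)CC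
F2 | step 15 | 14-epimeric hydroxy enoate, methyl (1E,3R,4R,7E,10Z,12S)-12-(tert-butyldimethylsilyloxy)-3-hydroxy-7,11-dimethyl-4-(prop-1-en-2-yl)cyclotetradeca-1,7,10-triene-1-carboxylate | C=C(C)[C@H]1CC/C(C)=C/C/C=C(/C)[C@@H](O[Si](C)(C)C(C)(C)C)CC/C(C(=O)OC)=C\[C@H]1O
F3 | step 15 | (14S)-benzoate, methyl (1E,3S,4R,7E,10Z,12S)-3-(benzoyloxy)-12-(tert-butyldimethylsilyloxy)-7,11-dimethyl-4-(prop-1-en-2-yl)cyclotetradeca-1,7,10-triene-1-carboxylate | C=C(C)[C@H]1CC/C(C)=C/C/C=C(/C)[C@@H](O[Si](C)(C)C(C)(C)C)CC/C(C(=O)OC)=C\[C@@H]1OC(=O)c2ccccc2
F4 | step 9 | homoallylic alcohol, (3E,7R,8R)-4-methyl-7-(prop-1-en-2-yl)-8,9-bis(triethylsilyloxy)non-3-en-1-ol | CC[Si](CC)(CC)OC[C@H](O[Si](CC)(CC)CC)[C@H](CC/C(C)=C/CCO)C(C)=C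
F5 | step 9 | β,γ-unsaturated aldehyde, (3E,7R,8R)-4-methyl-7-(prop-1-en-2-yl)-8,9-bis(triethylsilyloxy)non-3-enal | CC[Si](CC)(CC)OC[C@H](O[Si](CC)(CC)CC)[C@H](CC/C(C)=C/CC=O)C(C)=C
F6 | step 9 | Z-enoate, methyl (2Z,5E,9R,10R)-2,6-dimethyl-9-(prop-1-en-2-yl)-10,11-bis(triethylsilyloxy)undeca-2,5-dienoate | CC[Si](CC)(CC)OC[C@H](O[Si](CC)(CC)CC)[C@H](CC/C(C)=C/C/C=C(/C)C(=O)OC)C(C)=C
F7 | step 12 | Z-enal, (2Z,5E,9R,10R)-2,6-dimethyl-9-(prop-1-en-2-yl)-10,11-bis(triethylsilyloxy)undeca-2,5-dienal | CC[Si](CC)(CC)OC[C@H](O[Si](CC)(CC)CC)[C@H](CC/C(C)=C/C/C=C(/C)C=O)C(C)=C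
F8 | step 12 | β-hydroxy ester, (1S)-2-hydroxy-1,2,2-triphenylethyl (3S,4Z,7E,11R,12R)-3-hydroxy-4,8-dimethyl-11-(prop-1-en-2-yl)-12,13-bis(triethylsilyloxy)trideca-4,7-dienoate | CC[Si](CC)(CC)OC[C@H](O[Si](CC)(CC)CC)[C@H](CC/C(C)=C/C/C=C(/C)[C@@H](O)CC(=O)O[C@@H](c1ccccc1)C(O)(c1ccccc1)c1ccccc1)C(C)=C
F9 | step 12 | silylated β-hydroxy ester, (1S)-2-hydroxy-1,2,2-triphenylethyl (3S,4Z,7E,11R,12R)-3-(tert-butyldimethylsilyloxy)-4,8-dimethyl-11-(prop-1-en-2-yl)-12,13-bis(triethylsilyloxy)trideca-4,7-dienoate | CC[Si](CC)(CC)OC[C@H](O[Si](CC)(CC)CC)[C@H](CC/C(C)=C/C/C=C(/C)[C@@H](O[Si](C)(C)C(C)(C)C)CC(=O)O[C@@H](c1ccccc1)C(O)(c1ccccc1)c1ccccc1)C(C)=C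
F10 | step 12 | primary alcohol, (3S,4Z,7E,11R,12R)-3-(tert-butyldimethylsilyloxy)-4,8-dimethyl-11-(prop-1-en-2-yl)-12,13-bis(triethylsilyloxy)trideca-4,7-dien-1-ol | CC[Si](CC)(CC)OC[C@H](O[Si](CC)(CC)CC)[C@H](CC/C(C)=C/C/C=C(/C)[C@@H](O[Si](C)(C)C(C)(C)C)CCO)C(C)=C
F11 | step 12 | primary iodide, (3S,4Z,7E,11R,12R)-3-(tert-butyldimethylsilyloxy)-1-iodo-4,8-dimethyl-11-(prop-1-en-2-yl)-12,13-bis(triethylsilyloxy)trideca-4,7-diene | CC[Si](CC)(CC)OC[C@H](O[Si](CC)(CC)CC)[C@H](CC/C(C)=C/C/C=C(/C)[C@@H](O[Si](C)(C)C(C)(C)C)CCI)C(C)=C
F12 | step 14 | primary alcohol, methyl (5S,6Z,9E,13R,14R)-5-(tert-butyldimethylsilyloxy)-2-(diethoxyphosphoryl)-15-hydroxy-6,10-dimethyl-13-(prop-1-en-2-yl)-14-(triethylsilyloxy)pentadeca-6,9-dienoate | OC[C@H](O[Si](CC)(CC)CC)[C@H](CC/C(C)=C/C/C=C(/C)[C@@H](O[Si](C)(C)C(C)(C)C)CCC(C(=O)OC)P(=O)(OCC)OCC)C(C)=C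
A1 | alternative 1 | 17-membered propargyl 2-methylallyl ether with C9 tert-butyldimethylsilyl ether, E allyl alkene | C/C1=C\CC/C(C)=C/C/C=C(/C)[C@@H](O[Si](C)(C)C(C)(C)C)CCC#CCOC1
A2 | alternative 1 | 14-membered propargylic alcohol with C12–C13 alkyne | C=C(C)[C@H]1CC/C(C)=C/C/C=C(/C)[C@@H](O[Si](C)(C)C(C)(C)C)CCC#C[C@@H]1O
A3 | alternative 2 | 18-membered lactone, acyl part ending at C2, alcohol part the 2-methylallyl unit ending at C1 | O=C1CC/C(C)=C/C/C=C(/C)[C@@H](O[Si](C)(C)C(C)(C)C)CC/C(CO[Si](CC)(CC)CC)=C\[C@H](O[Si](CC)(CC)CC)/C=C(\C)CO1
A4 | alternative 2 | 14-membered ring C2-carboxylic acid, both C2 epimers | C=C(C)[C@H]1C(C(=O)O)C/C(C)=C/C/C=C(/C)[C@@H](O[Si](C)(C)C(C)(C)C)CC/C(CO[Si](CC)(CC)CC)=C\[C@@H]1O[Si](CC)(CC)CC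
A5 | alternative 3 | open-chain C2 phenyl sulfone with primary allylic chloride at C3 | ClC/C(C)=C/C/C=C(/C)[C@@H](O[Si](C)(C)C(C)(C)C)CC/C(CO[Si](CC)(CC)CC)=C\[C@H](O[Si](CC)(CC)CC)[C@H](CS(=O)(=O)c1ccccc1)C(C)=C
A6 | alternative 3 | macrocyclic C2 phenyl sulfone, both C2 epimers | C=C(C)[C@H]1C(S(=O)(=O)c2ccccc2)C/C(C)=C/C/C=C(/C)[C@@H](O[Si](C)(C)C(C)(C)C)CC/C(CO[Si](CC)(CC)CC)=C\[C@@H]1O[Si](CC)(CC)CC
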